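| flask | substrate | partner | remark | time |
|---|---|---|---|---|
| midnight | 0.82 M | 0.55 equiv | run made earlier |  |
| summer | 0.82 M | 2.2 equiv | run made earlier |  |
| autumn | 1.6 M | 1.1 equiv | run made earlier |  |
| flask | 0.82 M | 1.10 equiv |  | 30 min |

| run | time / min | substrate / % | first product / % |
|---|---|---|---|
| midnight | 2.50 | 81 | 3 |
| midnight | 4.00 | 74 | 8 |
| midnight | 6.00 | 67 | 11 |
| midnight | 10.0 | 59 | 10 |
| midnight | 20.0 | 50 | 14 |
| midnight | 30.0 | 47 | 12 |
| summer | 2.00 | 52 | 15 |
| summer | 6.00 | 21 | 23 |
| summer | 10.0 | 13 | 24 |
| summer | 15.0 | 8 | 18 |
| summer | 25.0 | 6 | 15 |
| summer | 30.0 | 1 | 16 |
| autumn | 2.50 | 49 | 15 |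
| autumn | 5.00 | 32 | 20 |
| autumn | 8.00 | 27 | 20 |
| autumn | 15.0 | 19 | 21 |
| autumn | 30.0 | 16 | 20 |

(standard deviation of a reading: 1.5 percentage points)

- percent here means substrate units held: one idle adduct counts as two
- what is said of first product includes idle adduct
- what was read earlier has a scatter of 1.5 percentage points, one standard deviation
- steps under discussion: substrate + partner -> first product; substrate + partner -> other mono adduct; partner + first product -> bis adduct; partner + other mono adduct -> bis adduct; substrate + first product <-> idle adduct; first product <-> isomer of the product
- in an amount of first product, one idle adduct counts as one first product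

- how much substrate there is at 30 min, in percent of the substrate charged
- how much first product there is at 30 min, in percent of the substrate charged
- how much other mono adduct there is at 30 min, in percent of the substrate charged
- how much bis adduct there is at 30 min, in percent of the substrate charged

Late in the autumn run, between 15.0 min and 30.0 min, substrate falls only from 19% to 16%, and I use that slope to decide whether the flask is stopped at 30 min or left longer. I read a late constant of 0.0115 /min and, from the start of the midnight run, a rate constant of 0.226 /M/min for substrate loss. Their quotient is the late [partner], which in the middle of that interval is 3.17% of the autumn substrate charge, a reading with all the scatter of its parents.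

Each substrate gone takes one partner, unless it sits in idle adduct, and each bis adduct takes a second partner. So I carry the margin, partner spent minus substrate gone per substrate charged, which equals bis adduct less the idle adducts counted singly.

The flask has the autumn equivalents at half the concentration and twice the time, so I read it as autumn at 15.0 min, with 6.34% of partner left by my estimate. The margin is then 22.7%. Waiting can draw on those 6.34% of partner, less whatever further substrate takes, against the margin already made, so I stop at 30 min.

The forecast gives 21% substrate, 19% first product, 40% other mono adduct and 16% bis adduct: “The late substrate slope implies about 14% partner left”. My margin alone stands above its bis adduct.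

The flask gives 20.9%, 20.2%, 25.9% and 26.6%.

    substrate + partner → first product (k = 0.00109 /M/s)
    substrate + partner → other mono adduct (k = 0.00201 /M/s)
    partner + first product → bis adduct (k = 8.24 × 10⁻⁴ /M/s)
    partner + other mono adduct → bis adduct (k = 0.00217 /M/s)
    substrate + first product ⇌ idle adduct, settled at all times (K = 1.51 /M)
    first product ⇌ isomer of the product (K = 0.144, k = 0.00194 /s)

Its margin is 22.4%, and the idle adducts counted singly add 4.15%, which makes the 26.6% of bis adduct. Left until 80 min, the same flask has 0.35% of its partner, the limiting reagent, and 17.6% substrate, so its margin is 27.3%. Idle adducts add 3.68%, and that flask holds 24.8% other mono adduct and 30.9% bis adduct.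

(The data come from a simulation with constants of no real substance, and the scatter is random.)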